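The strategy cuts the hexasubstituted benzene ring of the dihydroisocoumarin at C4a–C5 and C6–C7. C4a and C8a are shared with the δ-lactone ring, and C7 and C8 carry methyl and oxygen. These four carbons therefore come from a 2-pyrone that is already fused to the (R)-lactone. C5 with its arylmethyl arm and C6 with its oxygen come from the bis(trimethylsilyl) ketene acetal of a 3-arylpropanoic acid. One operation (cycloaddition, then loss of CO2 and silanol) closes the arene with all six substituents in place. The stereocentre is bought with methyl (R)-3-hydroxybutanoate. The chromone is annulated later onto the symmetric aryl ring, and BCl3 frees the three phenols.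

Key step: step 8

Remark: the keto lactone made in step 2 is drawn as the dione although it reacts through its 4-hydroxy enol tautomer. Methylmalonyl dichloride and tert-butyl but-2-ynoate are taken as catalogue chemicals.

Step 1
Reactants: 1 methyl (3R)-3-hydroxybutanoate; 2 tert-butyl acetate
Product: 3 tert-butyl (5R)-5-hydroxy-3-oxohexanoate
Conditions: 2 (4 equiv), LiN(iPr)2 (4 equiv), THF, −78 °C; then 1, −78 → −20 °C; AcOH quench
Reagents that add atoms: none
Why: Crossed Claisen condensation: the excess lithium enolate of 2 first deprotonates the hydroxyl group of 1 and then attacks the methyl ester, self-condensation of the bulky tert-butyl ester is slow, the β-keto ester is stored as its enolate until the quench, and no bond to the chiral-pool carbinol carbon is touched, so (R) is carried over.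

Step 2
Reactants: 3 tert-butyl (5R)-5-hydroxy-3-oxohexanoate
Product: 5 (6R)-6-methyloxane-2,4-dione, via hydroxy keto acid 4 (not isolated)
Conditions: CF3CO2H, CH2Cl2, 0 °C → rt
Reagents that add atoms: none
Why: Acidolysis of the tert-butyl ester gives 4, whose secondary hydroxyl group closes the six-membered lactone by acyl substitution faster than the β-keto acid loses CO2; the C–O bond at the stereocentre stays intact, so the configuration is retained.

Step 3
Reactants: 5 (6R)-6-methyloxane-2,4-dione; 6 methylmalonyl dichloride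
Product: 7 (7R)-4-hydroxy-3,7-dimethyl-7,8-dihydro-2H,5H-pyrano[4,3-b]pyran-2,5-dione
Conditions: 6 (1.1 equiv), toluene, 80–100 °C, N2 sweep to remove HCl
Reagents that add atoms: none
Why: Cyclic malonylation of a β-dicarbonyl compound: the enol of 5 is acylated at its oxygen and at C3 by the two acid chloride groups of 6 (six-membered closure, HCl as the only by-product), which is the reaction type that converts 4-hydroxycoumarins, 4-hydroxy-2-pyrones and cyclohexane-1,3-diones into fused 4-hydroxy-2-pyrones.

Step 4
Reactants: 7 (7R)-4-hydroxy-3,7-dimethyl-7,8-dihydro-2H,5H-pyrano[4,3-b]pyran-2,5-dione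
Product: 8 (7R)-4-methoxy-3,7-dimethyl-7,8-dihydro-2H,5H-pyrano[4,3-b]pyran-2,5-dione
Conditions: Me2SO4 (1.2 equiv), K2CO3 (1.5 equiv), acetone, rt
Reagents that add atoms: dimethyl sulfate COS(=O)(=O)OC
Why: Williamson-type O-alkylation of the acidic 4-hydroxy-2-pyrone under the conditions known to favour the 4-methoxy-2-pyrone over the isomeric 2-methoxy-4-pyrone, run at room temperature so that the weak base leaves the acidic C8 methylene group next to the lactone stereocentre alone.

Step 5
Reactants: 9 4-hydroxy-2,6-dimethoxybenzaldehyde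
Product: 10 4-(benzyloxy)-2,6-dimethoxybenzaldehyde
Conditions: BnBr, K2CO3, DMF, rt
Reagents that add atoms: benzyl bromide BrCc1ccccc1
Why: Williamson ether synthesis on the only phenol, made more acidic by the para formyl group; the benzyl ether later withstands amide base, heat and dilute acid and leaves by hydrogenolysis.

Step 6
Reactants: 10 4-(benzyloxy)-2,6-dimethoxybenzaldehyde; 11 Meldrum's acid (2,2-dimethyl-1,3-dioxane-4,6-dione)
Product: 14 3-[4-(benzyloxy)-2,6-dimethoxyphenyl]propanoic acid, via arylidene Meldrum's acid 12 (not isolated), via benzyl Meldrum's acid 13 (not isolated)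
Conditions: 11 (1.05 equiv), HCO2H–Et3N (5:2), 95–100 °C
Reagents that add atoms: none
Why: One-pot reductive Knoevenagel sequence: 10 condenses with 11 to 12, formate delivers hydride to the electron-poor alkene to give 13, and the water released in the condensation opens the dioxanedione, which loses acetone and CO2; no metal catalyst or hydrogen gas is present, so the benzyl ether is not at risk.

Step 7
Reactants: 14 3-[4-(benzyloxy)-2,6-dimethoxyphenyl]propanoic acid
Product: 16 1,1-bis(trimethylsilyloxy)-3-[4-(benzyloxy)-2,6-dimethoxyphenyl]prop-1-ene, via dilithium enediolate 15 (not isolated)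
Conditions: LiN(iPr)2 (2.2 equiv), THF, −78 → 0 °C; Me3SiCl (2.5 equiv), −78 °C → rt; pentane, filtration under argon, used crude
Reagents that add atoms: chlorotrimethylsilane C[Si](C)(C)Cl
Why: Double deprotonation gives enediolate 15, which the hard electrophile Me3SiCl silylates on both oxygens (the standard preparation of bis(silyl) ketene acetals); two identical silyloxy groups remove any question of alkene geometry, and the non-aqueous work-up avoids hydrolysis.

Step 8
Reactants: 8 (7R)-4-methoxy-3,7-dimethyl-7,8-dihydro-2H,5H-pyrano[4,3-b]pyran-2,5-dione; 16 1,1-bis(trimethylsilyloxy)-3-[4-(benzyloxy)-2,6-dimethoxyphenyl]prop-1-ene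
Product: 20 (3R)-5-{[4-(benzyloxy)-2,6-dimethoxyphenyl]methyl}-6-hydroxy-8-methoxy-3,7-dimethylisochroman-1-one, via bridged bicyclic lactone 17 (not isolated), via bis(silyloxy)cyclohexadiene 18 (not isolated), via aryl trimethylsilyl ether 19 (not isolated)
Conditions: 16 (2.5 equiv), toluene, 120 °C, sealed tube; then 1 M HCl, THF, rt
Reagents that add atoms: none
Why: The CH carbon of 16, the donor end of the ketene acetal, attacks C8a of 8 (future C4a), the only pyrone carbon that is vinylogous to both the pyrone and the δ-lactone carbonyl groups, and the resulting dienolate closes from the methyl-bearing C3 of 8 (future C7) onto the bis(silyloxy)carbenium carbon (future C6), so that a strongly asynchronous or stepwise inverse-electron-demand [4+2] cycloaddition gives the 2-oxabicyclo[2.2.2]octenone 17. Retro-[4+2] loss of CO2 from 17 gives cyclohexadiene 18, elimination of Me3SiOH across C5–C6 aromatises it to 19, and dilute acid cleaves the aryl silyl ether to 20. The closest known reaction type is the Diels–Alder/decarboxylation sequence of acyl-substituted 2-pyrones (coumalates, 3-carbomethoxy-2-pyrones and their ring-fused relatives) with ketene acetals, β-substituted ones included, which gives oxygenated benzoates. The one ring that is closed, the six-membered carbocycle, forms by intermolecular (4+2) annulation, four carbons from the diene and two from the dienophile, with C4a–C5 and C6–C7 as the new bonds. No stereocentre is created for good, because the three sp3 centres of 17 vanish on aromatisation, and the (R) centre is a spectator that is safe under neutral aprotic conditions, whereas a basic enolate would deprotonate the acidic C8 methylene group of 8 and invite β-elimination of the lactone carboxylate. The step has to deliver a single orientation, which follows from the matched polarity of the donor carbon and the doubly activated acceptor carbon, while two identical silyloxy groups allow only one aromatisation outcome, the free C6 phenol; 16 is used in excess because the silanol set free consumes part of it.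

Step 9
Reactants: 20 (3R)-5-{[4-(benzyloxy)-2,6-dimethoxyphenyl]methyl}-6-hydroxy-8-methoxy-3,7-dimethylisochroman-1-one
Product: 21 (3R)-5-{[4-(benzyloxy)-2,6-dimethoxyphenyl]methyl}-8-methoxy-3,7-dimethyl-6-(propan-2-yloxy)isochroman-1-one
Conditions: 2-bromopropane (excess), K2CO3, DMF, 60 °C
Reagents that add atoms: 2-bromopropane CC(C)Br
Why: Williamson ether synthesis on the only free hydroxyl group; carbonate is far too weak to deprotonate C4–H of the aromatic lactone, and the isopropyl ether is chosen because it survives hydrogenolysis, carbonate and cold MeSO3H and later leaves with BCl3.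

Step 10
Reactants: 21 (3R)-5-{[4-(benzyloxy)-2,6-dimethoxyphenyl]methyl}-8-methoxy-3,7-dimethyl-6-(propan-2-yloxy)isochroman-1-one
Product: 22 (3R)-5-[(4-hydroxy-2,6-dimethoxyphenyl)methyl]-8-methoxy-3,7-dimethyl-6-(propan-2-yloxy)isochroman-1-one
Conditions: H2 (1 atm), Pd/C, EtOAc–EtOH, rt
Reagents that add atoms: none
Why: Catalytic hydrogenolysis cleaves the only benzylic C–O bond; the diarylmethane C–C bonds, the homobenzylic lactone C–O bond and the alkyl aryl ethers are inert under these conditions.

Step 11
Reactants: 22 (3R)-5-[(4-hydroxy-2,6-dimethoxyphenyl)methyl]-8-methoxy-3,7-dimethyl-6-(propan-2-yloxy)isochroman-1-one; 23 tert-butyl but-2-ynoate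
Product: 24 tert-butyl (2E)-3-(3,5-dimethoxy-4-{[(3R)-8-methoxy-3,7-dimethyl-1-oxo-6-(propan-2-yloxy)isochroman-5-yl]methyl}phenoxy)but-2-enoate
Conditions: 23 (1.5 equiv), K2CO3 (0.3 equiv), DMF, 70 °C
Reagents that add atoms: none
Why: Base-catalysed oxa-Michael addition of the single, unhindered phenol to the alkynoate gives the thermodynamically preferred E enol ether; the tert-butyl ester is chosen so that the acid can later be released without hydroxide, which would open the lactone.

Step 12
Reactants: 24 tert-butyl (2E)-3-(3,5-dimethoxy-4-{[(3R)-8-methoxy-3,7-dimethyl-1-oxo-6-(propan-2-yloxy)isochroman-5-yl]methyl}phenoxy)but-2-enoate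
Product: 26 5,7-dimethoxy-6-{[(3R)-8-methoxy-3,7-dimethyl-1-oxo-6-(propan-2-yloxy)isochroman-5-yl]methyl}-2-methyl-4H-chromen-4-one, via aryloxycrotonic acid 25 (not isolated)
Conditions: P2O5–MeSO3H (1:10 w/w, Eaton's reagent), 0 °C → rt; ice water
Reagents that add atoms: none
Why: Ruhemann-type chromone synthesis: MeSO3H strips the tert-butyl ester to 25, reversible C-protonation of the push–pull enol ether lets the E acid reach the Z geometry, and the activated acyl group closes the pyranone by intramolecular Friedel–Crafts acylation ortho to the vinyl ether oxygen and para to a methoxy group; the two ortho positions are equivalent, so only one chromone can form.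

Step 13
Reactants: 26 5,7-dimethoxy-6-{[(3R)-8-methoxy-3,7-dimethyl-1-oxo-6-(propan-2-yloxy)isochroman-5-yl]methyl}-2-methyl-4H-chromen-4-one
Product: 27 6-{[(3R)-6,8-dihydroxy-3,7-dimethyl-1-oxoisochroman-5-yl]methyl}-5-hydroxy-7-methoxy-2-methyl-4H-chromen-4-one
Conditions: BCl3 (6 equiv), CH2Cl2, −78 → 0 °C; then H2O
Reagents that add atoms: none
Why: Lewis-acid ether cleavage: BCl3 chelated between a carbonyl oxygen and the peri methoxy group removes the chromone 5-O-methyl and the isochromanone 8-O-methyl groups, and it also cleaves the secondary isopropyl ether, whereas the unchelated chromone 7-methoxy group persists at or below 0 °C and the stereocentre is not involved.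

Compound list
1 | methyl (3R)-3-hydroxybutanoate | C[C@@H](O)CC(=O)OC | starting material
2 | tert-butyl acetate | CC(=O)OC(C)(C)C | starting material
3 | tert-butyl (5R)-5-hydroxy-3-oxohexanoate | C[C@@H](O)CC(=O)CC(=O)OC(C)(C)C | intermediate
4 | (5R)-5-hydroxy-3-oxohexanoic acid | C[C@@H](O)CC(=O)CC(=O)O | intermediate (not isolated)
5 | (6R)-6-methyloxane-2,4-dione, tautomer of (6R)-4-hydroxy-6-methyl-5,6-dihydro-2H-pyran-2-one | C[C@@H]1CC(=O)CC(=O)O1 | intermediate
6 | methylmalonyl dichloride | CC(C(Cl)=O)C(Cl)=O | starting material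
7 | (7R)-4-hydroxy-3,7-dimethyl-7,8-dihydro-2H,5H-pyrano[4,3-b]pyran-2,5-dione | O=C1OC2=C(C(=O)O[C@H](C)C2)C(O)=C1C | intermediate
8 | (7R)-4-methoxy-3,7-dimethyl-7,8-dihydro-2H,5H-pyrano[4,3-b]pyran-2,5-dione | O=C1OC2=C(C(=O)O[C@H](C)C2)C(OC)=C1C | intermediate
9 | 4-hydroxy-2,6-dimethoxybenzaldehyde | COc1cc(O)cc(OC)c1C=O | starting material
10 | 4-(benzyloxy)-2,6-dimethoxybenzaldehyde | COc1cc(OCc2ccccc2)cc(OC)c1C=O | intermediate
11 | Meldrum's acid (2,2-dimethyl-1,3-dioxane-4,6-dione) | CC1(C)OC(=O)CC(=O)O1 | starting material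
12 | 5-{[4-(benzyloxy)-2,6-dimethoxyphenyl]methylidene}-2,2-dimethyl-1,3-dioxane-4,6-dione | COc1cc(OCc2ccccc2)cc(OC)c1C=C1C(=O)OC(C)(C)OC1=O | intermediate (not isolated)
13 | 5-{[4-(benzyloxy)-2,6-dimethoxyphenyl]methyl}-2,2-dimethyl-1,3-dioxane-4,6-dione | COc1cc(OCc2ccccc2)cc(OC)c1CC1C(=O)OC(C)(C)OC1=O | intermediate (not isolated)
14 | 3-[4-(benzyloxy)-2,6-dimethoxyphenyl]propanoic acid | COc1cc(OCc2ccccc2)cc(OC)c1CCC(=O)O | intermediate
15 | dilithium 3-[4-(benzyloxy)-2,6-dimethoxyphenyl]prop-1-ene-1,1-diolate | [Li+].[Li+].[O-]C([O-])=CCc1c(OC)cc(OCc2ccccc2)cc1OC | intermediate (not isolated)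
16 | 1,1-bis(trimethylsilyloxy)-3-[4-(benzyloxy)-2,6-dimethoxyphenyl]prop-1-ene | C[Si](C)(C)OC(O[Si](C)(C)C)=CCc1c(OC)cc(OCc2ccccc2)cc1OC | intermediate
17 | 2-oxabicyclo[2.2.2]oct-5-en-3-one cycloadduct: C3 of 8 bonded to the acetal carbon and C8a of 8 bonded to the CH carbon of 16, (R)-δ-lactone still fused, three new sp3 centres undefined | CC12C(=O)OC3(C[C@@H](C)OC(=O)C3=C1OC)C(Cc4c(OC)cc(OCc5ccccc5)cc4OC)C2(O[Si](C)(C)C)O[Si](C)(C)C | intermediate (not isolated)
18 | (3R)-5-{[4-(benzyloxy)-2,6-dimethoxyphenyl]methyl}-8-methoxy-3,7-dimethyl-6,6-bis(trimethylsilyloxy)-3,4,5,6-tetrahydroisochromen-1-one (C5 undefined) | CC1=C(OC)C2=C(C[C@@H](C)OC2=O)C(Cc3c(OC)cc(OCc4ccccc4)cc3OC)C1(O[Si](C)(C)C)O[Si](C)(C)C | intermediate (not isolated)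
19 | (3R)-5-{[4-(benzyloxy)-2,6-dimethoxyphenyl]methyl}-8-methoxy-3,7-dimethyl-6-(trimethylsilyloxy)isochroman-1-one | Cc1c(OC)c2c(C[C@@H](C)OC2=O)c(Cc3c(OC)cc(OCc4ccccc4)cc3OC)c1O[Si](C)(C)C | intermediate (not isolated)
20 | (3R)-5-{[4-(benzyloxy)-2,6-dimethoxyphenyl]methyl}-6-hydroxy-8-methoxy-3,7-dimethylisochroman-1-one | COc1cc(OCc2ccccc2)cc(OC)c1Cc1c(O)c(C)c(OC)c2C(=O)O[C@H](C)Cc12 | intermediate
21 | (3R)-5-{[4-(benzyloxy)-2,6-dimethoxyphenyl]methyl}-8-methoxy-3,7-dimethyl-6-(propan-2-yloxy)isochroman-1-one | COc1cc(OCc2ccccc2)cc(OC)c1Cc1c(OC(C)C)c(C)c(OC)c2C(=O)O[C@H](C)Cc12 | intermediate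
22 | (3R)-5-[(4-hydroxy-2,6-dimethoxyphenyl)methyl]-8-methoxy-3,7-dimethyl-6-(propan-2-yloxy)isochroman-1-one | COc1cc(O)cc(OC)c1Cc1c(OC(C)C)c(C)c(OC)c2C(=O)O[C@H](C)Cc12 | intermediate
23 | tert-butyl but-2-ynoate | CC#CC(=O)OC(C)(C)C | starting material
24 | tert-butyl (2E)-3-(3,5-dimethoxy-4-{[(3R)-8-methoxy-3,7-dimethyl-1-oxo-6-(propan-2-yloxy)isochroman-5-yl]methyl}phenoxy)but-2-enoate | C/C(Oc1cc(OC)c(Cc2c(OC(C)C)c(C)c(OC)c3C(=O)O[C@H](C)Cc23)c(OC)c1)=C\C(=O)OC(C)(C)C | intermediate
25 | (2E)-3-(3,5-dimethoxy-4-{[(3R)-8-methoxy-3,7-dimethyl-1-oxo-6-(propan-2-yloxy)isochroman-5-yl]methyl}phenoxy)but-2-enoic acid | C/C(Oc1cc(OC)c(Cc2c(OC(C)C)c(C)c(OC)c3C(=O)O[C@H](C)Cc23)c(OC)c1)=C\C(=O)O | intermediate (not isolated)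
26 | 5,7-dimethoxy-6-{[(3R)-8-methoxy-3,7-dimethyl-1-oxo-6-(propan-2-yloxy)isochroman-5-yl]methyl}-2-methyl-4H-chromen-4-one | COc1cc2oc(C)cc(=O)c2c(OC)c1Cc1c(OC(C)C)c(C)c(OC)c2c1C[C@@H](C)OC2=O | intermediate
27 | 6-{[(3R)-6,8-dihydroxy-3,7-dimethyl-1-oxoisochroman-5-yl]methyl}-5-hydroxy-7-methoxy-2-methyl-4H-chromen-4-one (CNP0180307.1) | COc1cc2oc(C)cc(=O)c2c(O)c1Cc1c(O)c(C)c(O)c2c1C[C@@H](C)OC2=O | target

Total step count: 13.
Longest linear sequence: 10 steps (steps 1–4, then 8–13). The ketene acetal arm (steps 5–7) joins at step 8.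

Steps most likely to fail

Step 8.
- **What may go wrong:** the conjugate addition may be slow or reversible. The second bond joins two fully substituted carbons on a diene that the 3-methyl and 4-methoxy groups make less electron-poor, so it may not close before 16 is consumed by adventitious protons.
- **Fallback:** the C7 methyl group is left out of the diene and is introduced after aromatisation.
- The fallback sets out from 5. Malonyl dichloride (toluene, 80 °C) should give (7R)-4-hydroxy-7-methyl-7,8-dihydro-2H,5H-pyrano[4,3-b]pyran-2,5-dione F1.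
- Me2SO4/K2CO3 in acetone should then give (7R)-4-methoxy-7-methyl-7,8-dihydro-2H,5H-pyrano[4,3-b]pyran-2,5-dione F2.
- F2 is unsubstituted at the pyrone carbon that must bond to the acetal carbon. It therefore matches the 3-unsubstituted 5-acyl-2-pyrones for which the reaction with ketene acetals is established.
- With 16, under the conditions and work-up of step 8, F2 should give (3R)-5-{[4-(benzyloxy)-2,6-dimethoxyphenyl]methyl}-6-hydroxy-8-methoxy-3-methylisochroman-1-one F3.
- Magnesium-phenoxide-directed ortho-formylation (Casnati–Skattebøl; MgCl2, Et3N, paraformaldehyde, MeCN, reflux) can reach only C7, the sole free position ortho to the C6 phenol, and ignores the benzyloxy-substituted ring. It should give (3R)-5-{[4-(benzyloxy)-2,6-dimethoxyphenyl]methyl}-6-hydroxy-8-methoxy-3-methyl-1-oxoisochromane-7-carbaldehyde F4.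
- Ionic hydrogenation (Et3SiH, CF3CO2H, CH2Cl2, 0 °C) reduces the formyl group to methyl and comes back to the route at 20.

Step 3.
- **What may go wrong:** double O-acylation and oligomerisation may compete, and the dihydropyrone may degrade in hot HCl before the second acylation closes the ring.
- **Fallback:** the pyrone is built by two separate, milder acylations.
- The fallback sets out from 5. Coupling with 3-ethoxy-2-methyl-3-oxopropanoic acid (N,N'-dicyclohexylcarbodiimide, DMAP, CH2Cl2, rt) forms the enol ester. A DMAP-induced O-to-C acyl shift follows, as is known for 4-hydroxy-5,6-dihydro-2-pyrones.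
- This should give ethyl 3-[(6R)-4-hydroxy-6-methyl-2-oxo-5,6-dihydro-2H-pyran-3-yl]-2-methyl-3-oxopropanoate F5.
- DBU in toluene at 80 °C then closes the enol oxygen onto the ethyl ester. This is the usual cyclisation of 3,5-dioxo esters to 4-hydroxy-2-pyrones, and it comes back to the route at 7.

Step 12.
- **What may go wrong:** E-to-Z isomerisation of the enol ether may be slow. Decarboxylation of the protonated acid or acid-induced scission of the electron-rich diarylmethane could then overtake ring closure.
- **Fallback:** the aryl–carbonyl bond is made first and the pyranone is closed at O1–C2, so alkene geometry no longer matters.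
- The fallback sets out from 22 and so bypasses step 11 as well. Ac2O and BF3·OEt2 (CH2Cl2, rt → 45 °C; O-acetylation followed by Fries shift to either of the two equivalent ortho positions) should give (3R)-5-[(3-acetyl-4-hydroxy-2,6-dimethoxyphenyl)methyl]-8-methoxy-3,7-dimethyl-6-(propan-2-yloxy)isochroman-1-one F6.
- N,N-Dimethylacetamide dimethyl acetal (toluene, 100 °C) condenses at the acetyl methyl group under neutral conditions. It should give (3R)-5-({3-[(2E)-3-(dimethylamino)but-2-enoyl]-4-hydroxy-2,6-dimethoxyphenyl}methyl)-8-methoxy-3,7-dimethyl-6-(propan-2-yloxy)isochroman-1-one F7.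
- Warm AcOH induces conjugate addition of the phenol and loss of dimethylamine, and comes back to the route at 26.

Further compounds
F1 | step 8 | (7R)-4-hydroxy-7-methyl-7,8-dihydro-2H,5H-pyrano[4,3-b]pyran-2,5-dione | O=C1OC2=C(C(=O)O[C@H](C)C2)C(O)=C1
F2 | step 8 | (7R)-4-methoxy-7-methyl-7,8-dihydro-2H,5H-pyrano[4,3-b]pyran-2,5-dione | O=C1OC2=C(C(=O)O[C@H](C)C2)C(OC)=C1
F3 | step 8 | (3R)-5-{[4-(benzyloxy)-2,6-dimethoxyphenyl]methyl}-6-hydroxy-8-methoxy-3-methylisochroman-1-one | COc1cc(OCc2ccccc2)cc(OC)c1Cc1c(O)cc(OC)c2C(=O)O[C@H](C)Cc12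
F4 | step 8 | (3R)-5-{[4-(benzyloxy)-2,6-dimethoxyphenyl]methyl}-6-hydroxy-8-methoxy-3-methyl-1-oxoisochromane-7-carbaldehyde | COc1cc(OCc2ccccc2)cc(OC)c1Cc1c(O)c(C=O)c(OC)c2C(=O)O[C@H](C)Cc12
F5 | step 3 | ethyl 3-[(6R)-4-hydroxy-6-methyl-2-oxo-5,6-dihydro-2H-pyran-3-yl]-2-methyl-3-oxopropanoate | CCOC(=O)C(C)C(=O)C1=C(O)C[C@@H](C)OC1=O
F6 | step 12 | (3R)-5-[(3-acetyl-4-hydroxy-2,6-dimethoxyphenyl)methyl]-8-methoxy-3,7-dimethyl-6-(propan-2-yloxy)isochroman-1-one | CC(=O)c1c(O)cc(OC)c(Cc2c(OC(C)C)c(C)c(OC)c3C(=O)O[C@H](C)Cc23)c1OC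
F7 | step 12 | (3R)-5-({3-[(2E)-3-(dimethylamino)but-2-enoyl]-4-hydroxy-2,6-dimethoxyphenyl}methyl)-8-methoxy-3,7-dimethyl-6-(propan-2-yloxy)isochroman-1-one | C/C(N(C)C)=C\C(=O)c1c(O)cc(OC)c(Cc2c(OC(C)C)c(C)c(OC)c3C(=O)O[C@H](C)Cc23)c1OC
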